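**Plan**
Retrosynthesis (target numbering; ring A = benzo ring, ring B = quinone ring): ring B is opened at C4–C4a (the carbonyl carbon beside the chain-bearing carbon, and ring A) and at C2–C3 (methyl-bearing and chain-bearing carbons). This leads to the acyclic diazo ketone Ph–CH=C(Me)–C(=O)–C(=N2)–CH2–chain. The chain is then cut at C3–C1' (enolate alkylation), C12'–C13' (sulfone alkylation) and C24'–C25' (copper-catalysed Grignard coupling).
Enabling feature: O=C4–C3(chain)=C2(Me)–C1 together with C8a=C4a of ring A is a masked aryl-vinylketene (C4 = ketene carbon, C1 carried as CH). A carbene at C3 takes C2 over from C4 by a 1,2-shift, and C4 then closes onto C4a within a six-electron array, so both bonds form in one operation.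
Forward: two units of (2E,6E)-farnesyl acetate (ω-hydroxylated, brominated) and (S)-citronellyl bromide are joined into the C40 bromide. This alkylates the α'-enolate of (E)-3-methyl-4-phenylbut-3-en-2-one; diazo transfer, then light and heat, build ring B onto ring A as a 1-naphthol, and O2/Co(salen) oxidises C1 to complete the quinone.
Stereochemistry: C27 (R) is bought as (S)-citronellyl bromide (same spatial arrangement; the descriptor changes by CIP priority only) and is never touched. The six E-olefins come from farnesyl acetate and the E-selective SeO2 oxidation and only see SN2-type couplings at neighbouring CH2 groups.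

Key step: step 11

Remark: the only stereocentre is C27 of the side chain (R); "R40" below stands for the (2E,6E,10E,14E,18E,22E,27R)-3,7,11,15,19,23,27,31-octamethyldotriaconta-2,6,10,14,18,22,30-heptaen-1-yl group, and compounds 1, 4 and 15 are taken as commercial.

Step 1
Reactants: 1 (2E,6E)-farnesyl acetate
Product: 2 (2E,6E,10E)-12-hydroxy-3,7,11-trimethyldodeca-2,6,10-trien-1-yl acetate
Conditions: SeO2 (cat.), t-BuOOH, salicylic acid (cat.), CH2Cl2, 0 → 25 °C
Reagents that add atoms: selenium dioxide, O=[Se]=O (oxygen donor); tert-butyl hydroperoxide, CC(C)(C)OO (stoichiometric oxidant that regenerates it)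
Why: Riley allylic oxidation (ene reaction, then [2,3]-sigmatropic shift) should hydroxylate the (E)-methyl group of the terminal trisubstituted olefin, the most electron-rich one because the C2 olefin is deactivated by the allylic acetate.

Step 2
Reactants: 2 (2E,6E,10E)-12-hydroxy-3,7,11-trimethyldodeca-2,6,10-trien-1-yl acetate
Product: 3 (2E,6E,10E)-12-bromo-3,7,11-trimethyldodeca-2,6,10-trien-1-yl acetate
Conditions: CBr4, PPh3, CH2Cl2, –20 → 0 °C
Reagents that add atoms: carbon tetrabromide, BrC(Br)(Br)Br
Why: Appel reaction, in which the oxyphosphonium ion of the primary allylic alcohol is displaced by bromide in SN2 fashion, so acetate and olefin geometry should stay untouched.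

Step 3
Reactants: 4 (S)-citronellyl bromide; 3 (2E,6E,10E)-12-bromo-3,7,11-trimethyldodeca-2,6,10-trien-1-yl acetate
Product: 7 (2E,6E,10E,15R)-3,7,11,15,19-pentamethylicosa-2,6,10,18-tetraen-1-ol, via (S)-citronellylmagnesium bromide 5 (not isolated), via C25 acetate 6 (not isolated)
Conditions: 4, Mg, THF, 25 °C; then 3, Li2CuCl4 (3 mol%), THF, –78 → –20 °C; crude 6, K2CO3, MeOH, 25 °C
Reagents that add atoms: none
Why: Copper-catalysed cross-coupling of a primary alkyl Grignard reagent with an allylic bromide is α-selective and fast at –78 °C, so the acetate should survive until its deliberate methanolysis, and the stereocentre of 4, remote from the C–Mg bond, is carried through unchanged (S in 4 becomes R in 7 by CIP priority only).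

Step 4
Reactants: 7 (2E,6E,10E,15R)-3,7,11,15,19-pentamethylicosa-2,6,10,18-tetraen-1-ol
Product: 8 (2E,6E,10E,15R)-1-bromo-3,7,11,15,19-pentamethylicosa-2,6,10,18-tetraene
Conditions: PBr3 (0.4 equiv), Et2O, –10 °C
Reagents that add atoms: phosphorus tribromide, BrP(Br)Br
Why: Bromination of a primary allylic alcohol with PBr3 proceeds by SN2 displacement of a phosphite ester at low temperature, which should avoid allylic transposition and loss of E geometry.

Step 5
Reactants: 8 (2E,6E,10E,15R)-1-bromo-3,7,11,15,19-pentamethylicosa-2,6,10,18-tetraene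
Product: 9 [(2E,6E,10E,15R)-3,7,11,15,19-pentamethylicosa-2,6,10,18-tetraen-1-yl] phenyl sulfone
Conditions: PhSO2Na, DMF, 25 °C
Reagents that add atoms: sodium benzenesulfinate, [Na+].[O-]S(=O)c1ccccc1
Why: SN2 S-alkylation of the sulfinate by the primary allylic bromide should give the allylic sulfone with retention of olefin geometry.

Step 6
Reactants: 9 [(2E,6E,10E,15R)-3,7,11,15,19-pentamethylicosa-2,6,10,18-tetraen-1-yl] phenyl sulfone; 3 (2E,6E,10E)-12-bromo-3,7,11-trimethyldodeca-2,6,10-trien-1-yl acetate
Product: 11 (2E,6E,10E,14E,18E,22E,27R)-3,7,11,15,19,23,27,31-octamethyl-13-(phenylsulfonyl)dotriaconta-2,6,10,14,18,22,30-heptaen-1-yl acetate (both C13 epimers), via lithiated sulfone 10 (not isolated)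
Conditions: n-BuLi, THF/DMPU, –78 °C; then 3, –78 → –40 °C
Reagents that add atoms: none
Why: Sulfone alkylation, in which the α-sulfonyl allyl carbanion attacks the primary allylic bromide at its α-carbon, is a head-to-tail union that touches no double bond and should be much faster at –78 °C than attack on the acetate.

Step 7
Reactants: 11 (2E,6E,10E,14E,18E,22E,27R)-3,7,11,15,19,23,27,31-octamethyl-13-(phenylsulfonyl)dotriaconta-2,6,10,14,18,22,30-heptaen-1-yl acetate
Product: 13 (2E,6E,10E,14E,18E,22E,27R)-3,7,11,15,19,23,27,31-octamethyldotriaconta-2,6,10,14,18,22,30-heptaen-1-ol, via lithium alkoxide 12 (not isolated)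
Conditions: LiBHEt3, THF, –78 → 0 °C; then PdCl2(dppp) (5 mol%), 0 °C; aqueous work-up
Reagents that add atoms: none
Why: LiBHEt3 first cleaves the acetate to an alkoxide that cannot ionise, then zerovalent palladium formed from PdCl2(dppp) ionises the allylic sulfone and hydride is delivered to the less substituted allyl terminus (palladium-catalysed reductive desulfonylation), which should keep the trisubstituted E-olefin in place.

Step 8
Reactants: 13 (2E,6E,10E,14E,18E,22E,27R)-3,7,11,15,19,23,27,31-octamethyldotriaconta-2,6,10,14,18,22,30-heptaen-1-ol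
Product: 14 (2E,6E,10E,14E,18E,22E,27R)-1-bromo-3,7,11,15,19,23,27,31-octamethyldotriaconta-2,6,10,14,18,22,30-heptaene
Conditions: PBr3 (0.4 equiv), Et2O, –10 °C; used at once
Reagents that add atoms: phosphorus tribromide, BrP(Br)Br
Why: The same low-temperature SN2 bromination of a primary allylic alcohol as in step 4 should give the all-E bromide without transposition.

Step 9
Reactants: 15 (E)-3-methyl-4-phenylbut-3-en-2-one; 14 (2E,6E,10E,14E,18E,22E,27R)-1-bromo-3,7,11,15,19,23,27,31-octamethyldotriaconta-2,6,10,14,18,22,30-heptaene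
Product: 17 (1E)-2-methyl-1-phenyl-4-R40-but-1-en-3-one, via lithium dienolate 16 (not isolated)
Conditions: 15 (1.5 equiv), LiN(i-Pr)2, THF, –78 °C; then 14, –78 → –20 °C
Reagents that add atoms: none
Why: Kinetic deprotonation can only occur at the α'-methyl group (the α-carbon bears no hydrogen), and SN2 alkylation of the resulting cross-conjugated dienolate by the primary allylic bromide (enolate alkylation) should proceed without allylic transposition, the excess of enolate suppressing dialkylation.

Step 10
Reactants: 17 (1E)-2-methyl-1-phenyl-4-R40-but-1-en-3-one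
Product: 19 (1E)-4-diazo-2-methyl-1-phenyl-4-R40-but-1-en-3-one, via trifluoroacetyl ketone 18 (not isolated)
Conditions: LiN(SiMe3)2, THF, –78 °C; CF3CO2CH2CF3; aq HCl work-up; then MsN3, Et3N, H2O (1 equiv), MeCN, 25 °C
Reagents that add atoms: methanesulfonyl azide, CS(=O)(=O)N=[N+]=[N-] (the two nitrogen atoms of 19); 2,2,2-trifluoroethyl trifluoroacetate, O=C(OCC(F)(F)F)C(F)(F)F (its trifluoroacetyl group is carried by intermediate 18 only)
Why: Regitz diazo transfer in its detrifluoroacetylative form: kinetic trifluoroacetylation activates the α'-methylene as a 1,3-diketone, to which the sulfonyl azide transfers N2 with loss of the trifluoroacetyl group as its sulfonamide, under conditions that should spare the enone and the chain olefins.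

Step 11
Reactants: 19 (1E)-4-diazo-2-methyl-1-phenyl-4-R40-but-1-en-3-one
Product: 24 3-methyl-2-R40-naphthalen-1-ol, via (E)-vinylketene 20 (not isolated), via cyclobutenone 21 (not isolated), via (Z)-vinylketene 22 (not isolated), via dienone 23 (not isolated)
Conditions: hν (Pyrex-filtered medium-pressure Hg lamp, >300 nm), degassed toluene (0.005 M), 25 °C; then 110 °C in the dark
Reagents that add atoms: none
Why: Light expels N2 from the diazo ketone and the 1-methyl-2-phenylvinyl group shifts from the carbonyl carbon to the diazo carbon (photochemical Wolff rearrangement), which forms the bond between the chain-bearing and the methyl-bearing carbons and leaves the old carbonyl carbon as the ketene carbon of 20. In 20 the phenyl ring is trans to the ketene, so 20 closes to cyclobutenone 21 (4π, conrotatory; a temporary four-membered ring), which at 110 °C reopens reversibly in both senses; the isomer 22 with phenyl cis to the ketene undergoes thermal disrotatory 6π-electrocyclisation of the ketene carbon onto an ortho carbon of ring A, the closure that makes ring B, and dienone 23 tautomerises to the naphthol. The closest known reaction types are the vinylketene-forming photo-Wolff step and the final electrocyclisation of the Danheiser benzannulation, and the thermal rearrangement of 4-arylcyclobutenones to 1-naphthols. No lasting stereocentre is created (those of 21 and 23 disappear on ring opening and aromatisation) and C27 is remote and untouched. The step needs migration to win over 1,2-hydrogen shift from the allylic CH2 beside the diazo carbon, favoured by direct irradiation of the s-Z conformer without a metal carbenoid, and it needs closure onto ring A and not onto a chain olefin, secured because only the aryl C=C completes a conjugated six-electron array with the dienylketene while high dilution keeps the ketene from dimerising. Regiochemistry is fixed by the substrate: the chain sits on the former diazo carbon, hence beside the new C–OH carbon, and the two ortho positions of the phenyl ring are equivalent.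

Step 12
Reactants: 24 3-methyl-2-R40-naphthalen-1-ol
Product: 25 2-methyl-3-[(2E,6E,10E,14E,18E,22E,27R)-3,7,11,15,19,23,27,31-octamethyldotriaconta-2,6,10,14,18,22,30-heptaen-1-yl]naphthalene-1,4-dione
Conditions: O2 (1 atm), Co(salen) (10 mol%, divalent cobalt), DMF/THF, 25 °C
Reagents that add atoms: dioxygen, O=O
Why: Cobalt–salen/O2 oxidation of a phenol to the para-quinone: the naphthoxyl radical should be oxygenated at C4, the only free ortho or para position because C2 carries the chain, and the neutral conditions should leave the 2-alkenyl side chain uncyclised.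

**Compound list**
1 | (2E,6E)-farnesyl acetate, (2E,6E)-3,7,11-trimethyldodeca-2,6,10-trien-1-yl acetate | CC(C)=CCC/C(C)=C/CC/C(C)=C/COC(C)=O | starting material
2 | (2E,6E,10E)-12-hydroxy-3,7,11-trimethyldodeca-2,6,10-trien-1-yl acetate | OC/C(C)=C/CC/C(C)=C/CC/C(C)=C/COC(C)=O | intermediate
3 | (2E,6E,10E)-12-bromo-3,7,11-trimethyldodeca-2,6,10-trien-1-yl acetate | BrC/C(C)=C/CC/C(C)=C/CC/C(C)=C/COC(C)=O | intermediate
4 | (S)-citronellyl bromide, (6S)-8-bromo-2,6-dimethyloct-2-ene | CC(C)=CCC[C@H](C)CCBr | starting material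
5 | (S)-citronellylmagnesium bromide | CC(C)=CCC[C@H](C)CC[Mg]Br | intermediate
6 | (2E,6E,10E,15R)-3,7,11,15,19-pentamethylicosa-2,6,10,18-tetraen-1-yl acetate | CC(C)=CCC[C@H](C)CCC/C(C)=C/CC/C(C)=C/CC/C(C)=C/COC(C)=O | intermediate
7 | (2E,6E,10E,15R)-3,7,11,15,19-pentamethylicosa-2,6,10,18-tetraen-1-ol | CC(C)=CCC[C@H](C)CCC/C(C)=C/CC/C(C)=C/CC/C(C)=C/CO | intermediate
8 | (2E,6E,10E,15R)-1-bromo-3,7,11,15,19-pentamethylicosa-2,6,10,18-tetraene | CC(C)=CCC[C@H](C)CCC/C(C)=C/CC/C(C)=C/CC/C(C)=C/CBr | intermediate
9 | [(2E,6E,10E,15R)-3,7,11,15,19-pentamethylicosa-2,6,10,18-tetraen-1-yl] phenyl sulfone | CC(C)=CCC[C@H](C)CCC/C(C)=C/CC/C(C)=C/CC/C(C)=C/CS(=O)(=O)c1ccccc1 | intermediate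
10 | 1-lithio derivative of sulfone 9 | CC(C)=CCC[C@H](C)CCC/C(C)=C/CC/C(C)=C/CC/C(C)=C/C([Li])S(=O)(=O)c1ccccc1 | intermediate
11 | (2E,6E,10E,14E,18E,22E,27R)-3,7,11,15,19,23,27,31-octamethyl-13-(phenylsulfonyl)dotriaconta-2,6,10,14,18,22,30-heptaen-1-yl acetate, both C13 epimers | CC(C)=CCC[C@H](C)CCC/C(C)=C/CC/C(C)=C/CC/C(C)=C/C(S(=O)(=O)c1ccccc1)C/C(C)=C/CC/C(C)=C/CC/C(C)=C/COC(C)=O | intermediate
12 | lithium alkoxide of the 13-(phenylsulfonyl) alcohol derived from 11 | CC(C)=CCC[C@H](C)CCC/C(C)=C/CC/C(C)=C/CC/C(C)=C/C(S(=O)(=O)c1ccccc1)C/C(C)=C/CC/C(C)=C/CC/C(C)=C/CO[Li] | intermediate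
13 | (2E,6E,10E,14E,18E,22E,27R)-3,7,11,15,19,23,27,31-octamethyldotriaconta-2,6,10,14,18,22,30-heptaen-1-ol (R40–OH) | CC(C)=CCC[C@H](C)CCC/C(C)=C/CC/C(C)=C/CC/C(C)=C/CC/C(C)=C/CC/C(C)=C/CC/C(C)=C/CO | intermediate
14 | (2E,6E,10E,14E,18E,22E,27R)-1-bromo-3,7,11,15,19,23,27,31-octamethyldotriaconta-2,6,10,14,18,22,30-heptaene (R40–Br) | CC(C)=CCC[C@H](C)CCC/C(C)=C/CC/C(C)=C/CC/C(C)=C/CC/C(C)=C/CC/C(C)=C/CC/C(C)=C/CBr | intermediate
15 | (E)-3-methyl-4-phenylbut-3-en-2-one | CC(=O)/C(C)=C/c1ccccc1 | starting material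
16 | lithium (E)-3-methyl-4-phenylbuta-1,3-dien-2-olate | C=C(O[Li])/C(C)=C/c1ccccc1 | intermediate
17 | (1E)-2-methyl-1-phenyl-4-R40-but-1-en-3-one | CC(C)=CCC[C@H](C)CCC/C(C)=C/CC/C(C)=C/CC/C(C)=C/CC/C(C)=C/CC/C(C)=C/CC/C(C)=C/CCC(=O)/C(C)=C/c1ccccc1 | intermediate
18 | (1E)-2-methyl-1-phenyl-4-R40-4-(trifluoroacetyl)but-1-en-3-one (keto/enol mixture) | CC(C)=CCC[C@H](C)CCC/C(C)=C/CC/C(C)=C/CC/C(C)=C/CC/C(C)=C/CC/C(C)=C/CC/C(C)=C/CC(C(=O)C(F)(F)F)C(=O)/C(C)=C/c1ccccc1 | intermediate
19 | (1E)-4-diazo-2-methyl-1-phenyl-4-R40-but-1-en-3-one | CC(C)=CCC[C@H](C)CCC/C(C)=C/CC/C(C)=C/CC/C(C)=C/CC/C(C)=C/CC/C(C)=C/CC/C(C)=C/CC(=[N+]=[N-])C(=O)/C(C)=C/c1ccccc1 | intermediate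
20 | (3E)-3-methyl-4-phenyl-2-R40-buta-1,3-dien-1-one (phenyl trans to the ketene) | CC(C)=CCC[C@H](C)CCC/C(C)=C/CC/C(C)=C/CC/C(C)=C/CC/C(C)=C/CC/C(C)=C/CC/C(C)=C/CC(=C=O)/C(C)=C/c1ccccc1 | intermediate
21 | 3-methyl-4-phenyl-2-R40-cyclobut-2-en-1-one (both C4 epimers) | CC(C)=CCC[C@H](C)CCC/C(C)=C/CC/C(C)=C/CC/C(C)=C/CC/C(C)=C/CC/C(C)=C/CC/C(C)=C/CC1=C(C)C(c2ccccc2)C1=O | intermediate
22 | (3Z)-3-methyl-4-phenyl-2-R40-buta-1,3-dien-1-one (phenyl cis to the ketene) | CC(C)=CCC[C@H](C)CCC/C(C)=C/CC/C(C)=C/CC/C(C)=C/CC/C(C)=C/CC/C(C)=C/CC/C(C)=C/CC(=C=O)/C(C)=C\c1ccccc1 | intermediate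
23 | 3-methyl-2-R40-8aH-naphthalen-1-one (keto tautomer of 24, both C8a epimers) | CC(C)=CCC[C@H](C)CCC/C(C)=C/CC/C(C)=C/CC/C(C)=C/CC/C(C)=C/CC/C(C)=C/CC/C(C)=C/CC1=C(C)C=C2C=CC=CC2C1=O | intermediate
24 | 3-methyl-2-R40-naphthalen-1-ol | CC(C)=CCC[C@H](C)CCC/C(C)=C/CC/C(C)=C/CC/C(C)=C/CC/C(C)=C/CC/C(C)=C/CC/C(C)=C/Cc1c(C)cc2ccccc2c1O | intermediate
25 | 2-methyl-3-[(2E,6E,10E,14E,18E,22E,27R)-3,7,11,15,19,23,27,31-octamethyldotriaconta-2,6,10,14,18,22,30-heptaen-1-yl]naphthalene-1,4-dione | CC(C)=CCC[C@H](C)CCC/C(C)=C/CC/C(C)=C/CC/C(C)=C/CC/C(C)=C/CC/C(C)=C/CC/C(C)=C/CC1=C(C)C(=O)c2ccccc2C1=O | target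

**Step count**
Total steps: 12. Longest linear sequence: 12 steps (1 → 25, steps 1–12; 3 is used twice, 4 and 15 enter as commercial materials).

**Steps most likely to fail**

Step 11. The excited diazo ketone or the carbene derived from it may undergo 1,2-hydrogen shift from the allylic CH2 instead of vinyl migration, and the ketene may be lost to dimerisation or to acylation of the naphthol before it reaches the geometry needed for ring closure. The fallback sets out from 14 and returns at 25; it gives up the ring construction and attaches the chain to a finished naphthalene. Commercial 1,4-dimethoxy-2-methylnaphthalene would be brominated at C3 with N-bromosuccinimide in MeCN to 2-bromo-1,4-dimethoxy-3-methylnaphthalene F1. Mg in THF would turn this into (1,4-dimethoxy-3-methylnaphthalen-2-yl)magnesium bromide F2, which would be coupled with bromide 14 under CuBr·SMe2 catalysis at –40 °C (α-selective aryl–allyl coupling with retention of the E-olefin) to 1,4-dimethoxy-2-methyl-3-R40-naphthalene F3. Oxidative demethylation of F3 with (NH4)2Ce(NO3)6 in MeCN/H2O at 0 °C would give 25.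

Step 9. Proton exchange between the product ketone and unreacted enolate may lead to double alkylation, and the lithium dienolate may react sluggishly with the long, hindered allylic bromide so that the bromide decomposes first. The fallback sets out from 14 and returns at 17; it builds the enone by olefination instead of enolate alkylation. Commercial diethyl (3-oxobutan-2-yl)phosphonate would be deprotonated twice (NaH, then n-BuLi, THF, 0 °C) to the sodium lithium dianion of diethyl (3-oxobutan-2-yl)phosphonate F4, which would be alkylated at its terminal CH2 by 14 to diethyl (3-oxo-4-R40-butan-2-yl)phosphonate F5. Horner–Wadsworth–Emmons reaction of F5 with benzaldehyde (NaH, THF, 0 → 25 °C) should give the (E)-enone 17.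

Step 3. The Grignard reagent may attack the acetate, or substitute it or the bromide with allylic transposition, so that the coupling loses chemo- and regioselectivity. The fallback sets out from 4 (with 3) and returns at 7; it replaces the organomagnesium nucleophile by a sulfone-stabilised carbanion. Bromide 4 with PhSO2Na in DMF would give (S)-citronellyl phenyl sulfone F6. Deprotonation with n-BuLi (THF, –78 °C) would give the lithiated sulfone F7, and alkylation with 3 would give (2E,6E,10E,15S)-3,7,11,15,19-pentamethyl-13-(phenylsulfonyl)icosa-2,6,10,18-tetraen-1-yl acetate F8 (both C13 epimers; the descriptor at C15 is S here by CIP priority only). Mg turnings in MeOH at 50 °C would cleave the C–S bond reductively and methanolyse the acetate in the same pot to give 7.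

**Further compounds**
F1 | step 11 | 2-bromo-1,4-dimethoxy-3-methylnaphthalene | COc1c(C)c(Br)c(OC)c2ccccc12
F2 | step 11 | (1,4-dimethoxy-3-methylnaphthalen-2-yl)magnesium bromide | COc1c(C)c([Mg]Br)c(OC)c2ccccc12
F3 | step 11 | 1,4-dimethoxy-2-methyl-3-[(2E,6E,10E,14E,18E,22E,27R)-3,7,11,15,19,23,27,31-octamethyldotriaconta-2,6,10,14,18,22,30-heptaen-1-yl]naphthalene | CC(C)=CCC[C@H](C)CCC/C(C)=C/CC/C(C)=C/CC/C(C)=C/CC/C(C)=C/CC/C(C)=C/CC/C(C)=C/Cc1c(C)c(OC)c2ccccc2c1OC
F4 | step 9 | sodium lithium dianion of diethyl (3-oxobutan-2-yl)phosphonate | [Na+].[Li+].[CH2-]C(=O)[C-](C)P(=O)(OCC)OCC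
F5 | step 9 | diethyl (3-oxo-4-R40-butan-2-yl)phosphonate, i.e. diethyl [(6E,10E,14E,18E,22E,26E,31R)-7,11,15,19,23,27,31,35-octamethyl-3-oxohexatriaconta-6,10,14,18,22,26,34-heptaen-2-yl]phosphonate | CC(C)=CCC[C@H](C)CCC/C(C)=C/CC/C(C)=C/CC/C(C)=C/CC/C(C)=C/CC/C(C)=C/CC/C(C)=C/CCC(=O)C(C)P(=O)(OCC)OCC
F6 | step 3 | (S)-citronellyl phenyl sulfone, {[(3S)-3,7-dimethyloct-6-en-1-yl]sulfonyl}benzene | CC(C)=CCC[C@H](C)CCS(=O)(=O)c1ccccc1
F7 | step 3 | 1-lithio derivative of (S)-citronellyl phenyl sulfone | CC(C)=CCC[C@H](C)CC([Li])S(=O)(=O)c1ccccc1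
F8 | step 3 | (2E,6E,10E,15S)-3,7,11,15,19-pentamethyl-13-(phenylsulfonyl)icosa-2,6,10,18-tetraen-1-yl acetate, both C13 epimers | CC(C)=CCC[C@H](C)CC(S(=O)(=O)c1ccccc1)C/C(C)=C/CC/C(C)=C/CC/C(C)=C/COC(C)=O
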